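The pyranone ring C is disconnected at C2–C3. C2 is a benzylic carbon bound to the ring oxygen O1, so in the precursor it is simply the CH2 of a 4-methoxybenzyl aryl ether, and C3 is the carbene carbon of an ortho diazoacetyl group. A chiral dirhodium carboxylate turns diazoketone 8 into a carbene that inserts into one enantiotopic benzylic C–H bond: one operation closes ring C, forms C2–C3 and sets the single stereocenter (2S). The precursor is assembled in four steps from 2,4,6-trihydroxyacetophenone by C-prenylation, regioselective bis-silylation, Mitsunobu etherification and detrifluoroacetylative diazo transfer; fluoride deprotection ends the route.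

Key step: step 5

Assumption (chemistry): the sense of induction of the chiral dirhodium carboxylate on this substrate cannot be assigned in advance. The route is written with Rh2(PTTL)4; whichever ligand hand favours the 2S product is used.

Step 1
Reactants: 1 1-(2,4,6-trihydroxyphenyl)ethanone; 2 1-bromo-3-methylbut-2-ene (prenyl bromide)
Product: 3 1-[2,4,6-trihydroxy-3-(3-methylbut-2-enyl)phenyl]ethanone
Conditions: 2 (1.0 equiv), 10% aq. KOH, 0 °C to rt
Reagents that add atoms: none
Why: C-allylation of an ambident phloroglucinol-type phenoxide is favoured in water, where hydrogen bonding masks the oxygen atoms, and because C3 and C5 are equivalent one equivalent of bromide should give a single mono-C-prenyl isomer, separable from O-alkylated and dialkylated material.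

Step 2
Reactants: 3 1-[2,4,6-trihydroxy-3-(3-methylbut-2-enyl)phenyl]ethanone
Product: 4 1-[2-hydroxy-3-(3-methylbut-2-enyl)-4,6-bis(triisopropylsilyloxy)phenyl]ethanone
Conditions: iPr3SiCl (2.2 equiv), imidazole, DMF, 0 °C to rt
Reagents that add atoms: triisopropylsilyl chloride, CC(C)[Si](Cl)(C(C)C)C(C)C
Why: Silyl ether formation should follow acidity and access, the non-chelated para hydroxyl reacting first and the bulky chloride then taking the less hindered ortho hydroxyl, which leaves the hydroxyl flanked by acetyl and prenyl and chelated to the carbonyl.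

Step 3
Reactants: 4 1-[2-hydroxy-3-(3-methylbut-2-enyl)-4,6-bis(triisopropylsilyloxy)phenyl]ethanone; 5 (4-methoxyphenyl)methanol
Product: 6 1-[2-[(4-methoxyphenyl)methoxy]-3-(3-methylbut-2-enyl)-4,6-bis(triisopropylsilyloxy)phenyl]ethanone
Conditions: PPh3, DIAD, THF, 0 °C to rt
Reagents that add atoms: none
Why: Mitsunobu etherification alkylates the remaining chelated phenol through the alkoxyphosphonium ion of the primary benzylic alcohol under neutral conditions that spare the aryl silyl ethers.

Step 4
Reactants: 6 1-[2-[(4-methoxyphenyl)methoxy]-3-(3-methylbut-2-enyl)-4,6-bis(triisopropylsilyloxy)phenyl]ethanone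
Product: 8 2-diazo-1-[2-[(4-methoxyphenyl)methoxy]-3-(3-methylbut-2-enyl)-4,6-bis(triisopropylsilyloxy)phenyl]ethanone, via trifluoromethyl 1,3-diketone 7 (not isolated)
Conditions: LiN(SiMe3)2, THF, −78 °C; CF3CO2CH2CF3, −78 °C; aq. HCl work-up; then MsN3, Et3N, H2O (1 equiv), MeCN, rt
Reagents that add atoms: methanesulfonyl azide, CS(=O)(=O)N=[N+]=[N-] (the two diazo nitrogen atoms of 8); 2,2,2-trifluoroethyl trifluoroacetate, FC(F)(F)COC(=O)C(F)(F)F (the trifluoroacetyl group of 7 only, lost again on the way to 8)
Why: Detrifluoroacetylative diazo transfer (Danheiser procedure), in which the kinetic lithium enolate of the methyl ketone is C-trifluoroacetylated to the activated diketone 7, which takes the diazo group from the sulfonyl azide and loses the trifluoroacetyl group as the N-acylsulfonamide.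

Step 5
Reactants: 8 2-diazo-1-[2-[(4-methoxyphenyl)methoxy]-3-(3-methylbut-2-enyl)-4,6-bis(triisopropylsilyloxy)phenyl]ethanone
Product: 10 (2S)-2-(4-methoxyphenyl)-8-(3-methylbut-2-enyl)-5,7-bis(triisopropylsilyloxy)-2,3-dihydrochromen-4-one, via rhodium carbene 9 (not isolated)
Conditions: Rh2(PTTL)4 (dirhodium tetrakis[N-phthaloyl-tert-leucinate], 1 mol %, enantiomer chosen for the 2S configuration of 10), CH2Cl2, 0 °C, slow addition of 8 at high dilution
Reagents that add atoms: none
Why: The dirhodium carboxylate expels N2 from 8 to give the electrophilic carbene 9, whose carbene carbon (the future C3) inserts into a benzylic C–H bond of the ortho 4-methoxybenzyl ether through a three-centre, hydride-transfer-like transition state, so that the C2–C3 bond forms while the hydrogen moves to C3. The closest known reaction type is the dirhodium-carboxylate-catalysed intramolecular C–H insertion of ortho-alkoxyaryl α-diazoketones next to the ether oxygen, which gives chroman-4-ones and has enantioselective versions with chiral carboxylate ligands. Ring C closes as a six-membered ring by 1,6 C–H insertion along the chain C3–C4–C4a–C8a–O1–C2; a five-ring insertion is not available because the fifth atom is the ether oxygen. C2 is the only stereocenter and is set under catalyst control, the chiral ligand sphere choosing between the two enantiotopic benzylic hydrogens. The step needs insertion to win over oxonium ylide formation at the ether oxygen (which would end in a 1,2-benzyl shift to a benzofuranone), over cyclopropanation of the prenyl alkene and over reaction at the other ortho oxygen. This should be secured by the double activation of the C–H bond (α-oxygen and 4-methoxyphenyl), by the known preference of dirhodium carboxylates for insertion over ylide formation, by the low basicity of the aryl ether oxygen conjugated to the ketone, by the meta position of the prenyl group (out of intramolecular reach, with dilution suppressing the bimolecular path) and by the bulky silyl ether, which offers no C–H bond within a six-membered transition state.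

Step 6
Reactants: 10 (2S)-2-(4-methoxyphenyl)-8-(3-methylbut-2-enyl)-5,7-bis(triisopropylsilyloxy)-2,3-dihydrochromen-4-one
Product: 11 (2S)-5,7-dihydroxy-2-(4-methoxyphenyl)-8-(3-methylbut-2-enyl)-2,3-dihydrochromen-4-one
Conditions: Bu4NF, AcOH, THF, 0 °C
Reagents that add atoms: none
Why: Fluoride-induced cleavage of both aryl silyl ethers, buffered with acetic acid so that no phenoxide or enolate persists to open ring C by retro-oxa-Michael reaction and erode C2, under conditions that leave the prenyl alkene untouched.

Compound list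
1 | 1-(2,4,6-trihydroxyphenyl)ethanone | CC(=O)c1c(O)cc(O)cc1O | starting material
2 | 1-bromo-3-methylbut-2-ene | CC(C)=CCBr | starting material
3 | 1-[2,4,6-trihydroxy-3-(3-methylbut-2-enyl)phenyl]ethanone | CC(=O)c1c(O)cc(O)c(CC=C(C)C)c1O | intermediate
4 | 1-[2-hydroxy-3-(3-methylbut-2-enyl)-4,6-bis(triisopropylsilyloxy)phenyl]ethanone | CC(=O)c1c(O[Si](C(C)C)(C(C)C)C(C)C)cc(O[Si](C(C)C)(C(C)C)C(C)C)c(CC=C(C)C)c1O | intermediate
5 | (4-methoxyphenyl)methanol | COc1ccc(CO)cc1 | starting material
6 | 1-[2-[(4-methoxyphenyl)methoxy]-3-(3-methylbut-2-enyl)-4,6-bis(triisopropylsilyloxy)phenyl]ethanone | CC(=O)c1c(O[Si](C(C)C)(C(C)C)C(C)C)cc(O[Si](C(C)C)(C(C)C)C(C)C)c(CC=C(C)C)c1OCc1ccc(OC)cc1 | intermediate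
7 | 4,4,4-trifluoro-1-[2-[(4-methoxyphenyl)methoxy]-3-(3-methylbut-2-enyl)-4,6-bis(triisopropylsilyloxy)phenyl]butane-1,3-dione | FC(F)(F)C(=O)CC(=O)c1c(O[Si](C(C)C)(C(C)C)C(C)C)cc(O[Si](C(C)C)(C(C)C)C(C)C)c(CC=C(C)C)c1OCc1ccc(OC)cc1 | intermediate (not isolated)
8 | 2-diazo-1-[2-[(4-methoxyphenyl)methoxy]-3-(3-methylbut-2-enyl)-4,6-bis(triisopropylsilyloxy)phenyl]ethanone | [N-]=[N+]=CC(=O)c1c(O[Si](C(C)C)(C(C)C)C(C)C)cc(O[Si](C(C)C)(C(C)C)C(C)C)c(CC=C(C)C)c1OCc1ccc(OC)cc1 | intermediate
9 | rhodium carbene formed from 8 (carbene carbon on one rhodium atom of the Rh2(PTTL)4 core; the SMILES shows the carbene unit on rhodium and omits the second rhodium atom and the four carboxylate ligands) | [Rh]=CC(=O)c1c(O[Si](C(C)C)(C(C)C)C(C)C)cc(O[Si](C(C)C)(C(C)C)C(C)C)c(CC=C(C)C)c1OCc1ccc(OC)cc1 | intermediate (not isolated)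
10 | (2S)-2-(4-methoxyphenyl)-8-(3-methylbut-2-enyl)-5,7-bis(triisopropylsilyloxy)-2,3-dihydrochromen-4-one | COc1ccc([C@@H]2CC(=O)c3c(O[Si](C(C)C)(C(C)C)C(C)C)cc(O[Si](C(C)C)(C(C)C)C(C)C)c(CC=C(C)C)c3O2)cc1 | intermediate
11 | (2S)-5,7-dihydroxy-2-(4-methoxyphenyl)-8-(3-methylbut-2-enyl)-2,3-dihydrochromen-4-one | COc1ccc([C@@H]2CC(=O)c3c(O)cc(O)c(CC=C(C)C)c3O2)cc1 | target

Total step count: 6. Longest linear sequence: 6 steps (1 to 11).

Steps most likely to fail

Step 5 (key step). The carbene may be captured by the ether oxygen and then undergo a 1,2-shift of the 4-methoxybenzyl group, or the insertion may discriminate poorly between the two enantiotopic benzylic hydrogens. The fallback sets out from compound 4 and comes back at compound 10. The free phenol of 4 would be acylated with 4-methoxybenzoyl chloride (Et3N, DMAP, CH2Cl2) to the aryl 4-methoxybenzoate F1. Treatment with LiN(SiMe3)2 in THF should bring about the Baker–Venkataraman acyl transfer, in which the ketone enolate carbon attacks the ester carbonyl through a six-membered cyclic adduct and so still makes the C2–C3 bond, to give the 1,3-diketone F2. Cyclodehydration with catalytic p-toluenesulfonic acid in warm toluene should give the flavone F3. A copper hydride asymmetric conjugate reduction (Cu(OAc)2, the enantiomer of DTBM-SEGPHOS that delivers 2S, a silane, t-BuOH, toluene), a known reaction of chromones, would then set C2 and return 10.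

Step 2. Silylation may take place at the wrong ortho hydroxyl or at all three, because the two ortho hydroxyls differ only in their neighbour. The fallback sets out from compound 1 and comes back at compound 6; it fixes the regiochemistry by mechanism and also bypasses steps 1 and 3. Mono-silylation of the non-chelated para hydroxyl of 1 (iPr3SiCl, 1 equiv, imidazole) should give the 4-silyl ether F4. A first Mitsunobu reaction with 5 should give the mono 4-methoxybenzyl ether F5, and a second one with 3-methylbut-2-en-1-ol the prenyl ether F6. A tandem Claisen–Cope rearrangement catalysed by Eu(fod)3 (CHCl3, 60 °C) should carry the prenyl group to the position para to the oxygen it leaves, which is the carbon next to the benzyl ether oxygen, giving the phenol F7. Silylation of the freed hydroxyl (iPr3SiCl, imidazole) returns 6.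

Step 4. C-Trifluoroacetylation of the hindered, doubly ortho-substituted enolate may stay incomplete, or an aryl silyl ether may be lost in the basic diazo-transfer stage. The fallback sets out from compound 6 and comes back at compound 8. The ketone would be converted into the trimethylsilyl enol ether F8 (LiN(SiMe3)2, Me3SiCl, THF, −78 °C) and brominated with N-bromosuccinimide at −78 °C to the bromoketone F9. Reaction with N,N'-ditosylhydrazine and DBU in THF at 0 °C (alkylation of the hydrazine, then loss of two sulfinate ions) should give 8.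

Further compounds
F1 | step 5 | [2-acetyl-6-(3-methylbut-2-enyl)-3,5-bis(triisopropylsilyloxy)phenyl] 4-methoxybenzoate | CC(=O)c1c(O[Si](C(C)C)(C(C)C)C(C)C)cc(O[Si](C(C)C)(C(C)C)C(C)C)c(CC=C(C)C)c1OC(=O)c1ccc(OC)cc1
F2 | step 5 | 1-[2-hydroxy-3-(3-methylbut-2-enyl)-4,6-bis(triisopropylsilyloxy)phenyl]-3-(4-methoxyphenyl)propane-1,3-dione | COc1ccc(C(=O)CC(=O)c2c(O[Si](C(C)C)(C(C)C)C(C)C)cc(O[Si](C(C)C)(C(C)C)C(C)C)c(CC=C(C)C)c2O)cc1
F3 | step 5 | 2-(4-methoxyphenyl)-8-(3-methylbut-2-enyl)-5,7-bis(triisopropylsilyloxy)chromen-4-one | COc1ccc(-c2cc(=O)c3c(O[Si](C(C)C)(C(C)C)C(C)C)cc(O[Si](C(C)C)(C(C)C)C(C)C)c(CC=C(C)C)c3o2)cc1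
F4 | step 2 | 1-[2,6-dihydroxy-4-(triisopropylsilyloxy)phenyl]ethanone | CC(=O)c1c(O)cc(O[Si](C(C)C)(C(C)C)C(C)C)cc1O
F5 | step 2 | 1-[2-hydroxy-6-[(4-methoxyphenyl)methoxy]-4-(triisopropylsilyloxy)phenyl]ethanone | CC(=O)c1c(O)cc(O[Si](C(C)C)(C(C)C)C(C)C)cc1OCc1ccc(OC)cc1
F6 | step 2 | 1-[2-[(4-methoxyphenyl)methoxy]-6-(3-methylbut-2-enyloxy)-4-(triisopropylsilyloxy)phenyl]ethanone | CC(=O)c1c(OCC=C(C)C)cc(O[Si](C(C)C)(C(C)C)C(C)C)cc1OCc1ccc(OC)cc1
F7 | step 2 | 1-[6-hydroxy-2-[(4-methoxyphenyl)methoxy]-3-(3-methylbut-2-enyl)-4-(triisopropylsilyloxy)phenyl]ethanone | CC(=O)c1c(O)cc(O[Si](C(C)C)(C(C)C)C(C)C)c(CC=C(C)C)c1OCc1ccc(OC)cc1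
F8 | step 4 | trimethylsilyl enol ether of 6, [1-[2-[(4-methoxyphenyl)methoxy]-3-(3-methylbut-2-enyl)-4,6-bis(triisopropylsilyloxy)phenyl]ethenoxy]trimethylsilane | C=C(O[Si](C)(C)C)c1c(O[Si](C(C)C)(C(C)C)C(C)C)cc(O[Si](C(C)C)(C(C)C)C(C)C)c(CC=C(C)C)c1OCc1ccc(OC)cc1
F9 | step 4 | 2-bromo-1-[2-[(4-methoxyphenyl)methoxy]-3-(3-methylbut-2-enyl)-4,6-bis(triisopropylsilyloxy)phenyl]ethanone | BrCC(=O)c1c(O[Si](C(C)C)(C(C)C)C(C)C)cc(O[Si](C(C)C)(C(C)C)C(C)C)c(CC=C(C)C)c1OCc1ccc(OC)cc1
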